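We start with the easy step: both earlier runs rise fast, then stop far below full yield, Saturday's at 11.8% and Sunday's at 57.0%.

| setting | Saturday's | Sunday's | violet | ochre | teal | green | blue |
|---|---|---|---|---|---|---|---|
| Q | 0.050 M | 0.050 M | 0.050 M | 0.050 M | 0.050 M | 0.050 M | 0.050 M |
| L | 0.017 mol% | 0.18 mol% | 0.066 mol% | 0.03 mol% | 0.25 mol% | 0.2 mol% | 0.04 mol% |
| remark | run made earlier | run made earlier |  |  |  |  |  |
| time |  |  | 5.0 h | 5.0 h | 5.0 h | 5.0 h | 5.0 h |

| run | time / h | G / % |
|---|---|---|
| Saturday's | 0.200 | 5.7 |
| Saturday's | 0.500 | 8.4 |
| Saturday's | 1.00 | 10.8 |
| Saturday's | 2.50 | 11.8 |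
| Sunday's | 0.200 | 41.9 |
| Sunday's | 0.500 | 55.2 |
| Sunday's | 1.00 | 57.0 |
| Sunday's | 2.50 | 54.8 |

(standard deviation of a reading: 0.5 percentage points)

1. ranking by amount of G, in percent of the Q charged, from high to low, at 5.0 h (violet / ochre / teal / green / blue)
2. the amount of G, in percent of the Q charged of the flask you put first, at 5.0 h
3. the amount of G, in percent of the Q charged of the flask you put last, at 5.0 h

Our reckoning supposes that Q is shared between a path through L and a rival path, both first order in Q. Dividing one rate by the other then removes Q and time together, so with L supposed to stay as charged, the split stays the same throughout the run.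

Take time first. By hand, we take Sunday's late fall as a slow wearing down of G, which waiting would carry further. Sunday's fall from 57.0% to 54.8% reads as 0.0262 h⁻¹, which leaves a factor 0.877 at 5.0 h. Carried back to the start at that pace, the plateaus read 12.6% for Saturday's run and 58.5% for Sunday's.

Sunday's readings then give 1.41 as the branching ratio, the G made per Q lost any other way, a selectivity factor free of time.

Next comes the loading. If the path through L is first order in L, the ratio should follow the loading. Saturday's ratio is 0.144, so Sunday's stands 9.79 times higher for a loading 10.6 times higher, which is close for a reading of 11.8% with a scatter of 0.5 percentage points.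

Scaling by loading gives teal a ratio of 1.96 and ochre 0.235. With the factor for time, we expect 58.1% in teal and 16.7% in ochre, and we rank the flasks by their loading of L.

The third setting, the amount of Q, stands at 0.050 M in every flask, so it separates none of them.

The forecast gives teal > green > violet > blue > ochre, with 58% and 17.5%, and says “Decay is unlikely to reverse the ranking.”

The simulation gives teal > green > violet > blue > ochre, with 57.7% first and 16.6% last.

    Q + L → L + G (k = 42000 M⁻¹ h⁻¹)
    G ⇌ D (K = 6.60, k = 0.0280 h⁻¹)
    Q → Z (k = 2.70 h⁻¹)

The path from Q to Z is the main reason for ochre's low figure: with that path taken away, ochre gives 86.6% instead of 16.6%. At 5.00 h ochre has 0% of its Q and 100% of its L left, and its Z stands at 81.1% of the Q charged, where the ratio puts 81.0%. A further flask, charged like teal but with 0.62 mol% of L, reckons a ratio of 4.86, which with the same factor means 72.7% of G, and that flask gives 72.2%.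

(The runs are calculated on assumed constants, noise included.)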